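The readings are simulated for substances that don't exist, and the scatter is random.

L, the substrate, goes over to X and G in a closed flask with E, and you want the ratio of X to G in a new flask, early and late.

| setting | teal | amber | flask |
|---|---|---|---|
| L | 0.050 M | 0.20 M | 0.10 M |
| E | 0.090 M | 0.090 M | 0.0900 M |
| remark | run made earlier | run made earlier |  |
| time |  |  | 4.0 d |

| run | time / d | X / % | G / % |
|---|---|---|---|
| teal | 0.250 | 2.1 | 34.6 |
| teal | 0.833 | 6.0 | 69.1 |
| teal | 1.67 | 5.9 | 86.7 |
| teal | 2.50 | 5.5 | 93.1 |
| teal | 3.00 | 6.2 | 92.8 |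
| amber | 0.250 | 3.3 | 33.8 |
| amber | 0.833 | 4.6 | 68.9 |
| amber | 1.67 | 5.4 | 86.8 |
| amber | 2.50 | 6.6 | 93.0 |
| amber | 3.00 | 5.7 | 92.6 |

(each reading ± 0.5 percentage points)

- ratio of X to G at 3.0 min
- ratio of X to G at 4.0 d
- which of X and G there is more of at 4.0 d

- a reading or a percentage of X counts all its forms, free or not

Late on, both runs stand still and look alike, at 0.050 M and at 0.20 M of L. So take the late ratio, X over G summed over the last two readings of both runs, 0.0646. If X and G pass into each other, forward rate equals back rate there and time drops out of their quotient: thermodynamic control. My reckoning is therefore 0.0646 at 4.0 d in the new flask, with G ahead. The earliest reading is at 0.250 d, so for 3.0 min this gives me no number.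

The forecast says 0.072 at 3.0 min and 0.065 at 4.0 d, with G ahead, calling the ratio “essentially constant within scatter”.

The flask gives 8.18 at 3.0 min and 0.0625 at 4.0 d, with G at 93.9 % of the L charged, more than X at 5.87 %.

    L ⇌ D (K = 3.10, k = 4.70 × 10⁻⁴ s⁻¹)
    L ⇌ Z (K = 0.680, k = 0.00820 s⁻¹)
    L → X (k = 9.10 × 10⁻⁵ s⁻¹)
    X ⇌ G (K = 16.0, k = 0.00120 s⁻¹)
    J ⇌ X, rate k5*(cs5 - [X]) while solid is left; crystals form when [X] > cs5 (solubility = 20.0 mM, k = 0.00640 s⁻¹)

Take away the falling back of G to X and the flask's ratio at 4.0 d sinks from 0.0625 to 3.18 × 10⁻⁵. The step between X and G, taken alone, relaxes with a half-life of 0.151 h, far shorter than 4.0 d but longer than 3.0 min, and at 3.0 min the flask's ratio stands far above the late 0.0646. Late on, 0.0646 times the flask's G gives 6.07 % X. The neighbour flask with 0.40 M of L ends at a ratio of 0.247, with X at 19.8 % of the L charged, all its forms counted, and G at 80.0 %. In that neighbour flask, 0.0646 times G reckons 5.17 % X in solution, which by this reckoning leaves 14.6 % for the crystals J, and the neighbour flask holds 14.8 % of J.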